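**Retrosynthetic overview**
1. Target 7 ⇒ cut the C3–O bond. C3-lithiated flavone 4 reacts with peroxydisulfate, which delivers oxygen and sulfur together as one OSO3 unit. Silyl groups and counter-ion come off in the same flask.
2. 4 ⇒ bis-silyl ether 3 ⇒ pilloin 2. Only the two acidic OH groups are masked.
3. 2 ⇒ cut the 7-O–CH3 bond: diosmetin 1 + MeI under acidity control.
4. No ring is formed. Rings A, B and C are bought intact in 1 (bulk flavone, aglycone of the drug diosmin), and every bond made on the skeleton is a C–O bond.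

Assumption: the target has no stereocentre (achiral), so no enantiomer question arises; it is delivered as the free hydrogen sulfate as drawn, and (Bu4N)2S2O8 is taken as a stock reagent (a known THF-soluble salt, obtainable by salt exchange of K2S2O8 with Bu4NHSO4).

**Step 1**
Reactants: 1 diosmetin (5,7,3'-trihydroxy-4'-methoxyflavone)
Product: 2 pilloin (5,3'-dihydroxy-7,4'-dimethoxyflavone)
Conditions: MeI (1.05 equiv), K2CO3 (1.0 equiv), DMF, 0 °C → rt, 12 h
Reagents that add atoms: iodomethane (MeI), IC
Why: Williamson-type SN2 O-methylation under acidity control: the 7-OH (vinylogous acid through the C4 carbonyl, pKa about 7) is the only phenol ionised by one equivalent of K2CO3, the 3'-OH is about two pKa units weaker, the 5-OH is locked in its hydrogen bond to C4=O, and no stereocentre is involved.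

**Step 2**
Reactants: 2 pilloin
Product: 3 5,3'-bis-O-TBS-pilloin (5-(tert-butyldimethylsilyloxy)-2-[3-(tert-butyldimethylsilyloxy)-4-methoxyphenyl]-7-methoxy-4H-chromen-4-one)
Conditions: TBSOTf (2.6 equiv), 2,6-lutidine (3.5 equiv), CH2Cl2, 0 °C → rt, 3 h; NaHCO3 wash; short plug of Et3N-deactivated silica
Reagents that add atoms: tert-butyldimethylsilyl trifluoromethanesulfonate (TBSOTf), CC(C)(C)[Si](C)(C)OS(=O)(=O)C(F)(F)F
Why: Silyl ether protection with a silyl triflate: TBSOTf is electrophilic enough to silylate even the chelated 5-OH, any O-silylated benzopyrylium formed at C4=O reverts to the flavone on the NaHCO3 wash, and both protons that would consume the base of step 3 are masked by groups that fluoride removes without touching a sulfate ester.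

**Step 3**
Reactants: 3 5,3'-bis-O-TBS-pilloin
Product: 7 ombuin 3-O-sulfate (5-hydroxy-2-(3-hydroxy-4-methoxyphenyl)-7-methoxy-4-oxo-4H-chromen-3-yl hydrogen sulfate), via C3-lithiated flavone 4 (not isolated), via silylated Bu4N sulfate salt 5 (not isolated), via Bu4N ombuin 3-O-sulfate 6 (not isolated)
Conditions: LiN(iPr)2 (1.3 equiv), THF, −78 °C, 20 min; (Bu4N)2S2O8 (1.2 equiv, dried) in THF, −78 → −30 °C; MeOH; KHF2 (2.5 equiv), MeOH, rt, 1 h; n-BuOH extraction of the Bu4N+ ion pair; sulfonated polystyrene resin (H+ form), MeOH–H2O, 0 °C; LH-20 dextran gel; freeze-drying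
Reagents that add atoms: bis(tetrabutylammonium) peroxydisulfate, CCCC[N+](CCCC)(CCCC)CCCC.CCCC[N+](CCCC)(CCCC)CCCC.[O-]S(=O)(=O)OOS(=O)(=O)[O-] (gives the OSO3 unit of 5, 6 and 7 and the cation of 5 and 6); lithium diisopropylamide LiN(iPr)2, [Li+].CC(C)[N-]C(C)C (its lithium appears only in 4)
Why: Proposed new method: carbonyl-directed deprotonation of C3–H (known for fully O-protected flavones) gives vinyllithium 4, whose carbanion is proposed to attack the σ* orbital of the O–O bond of soluble peroxydisulfate in an SN2 displacement at oxygen, with Li+ bridging to a sulfonate oxygen and SO4(2−) leaving, so the C3–O bond and the complete OSO3− group arrive in one event; an electron-transfer path would give a caged vinyl radical/sulfate radical anion pair that collapses to the same C–O bond, cage escape only returns 3, and attack at the anionic tetrahedral sulfur is disfavoured; the closest known reaction types are the Elbs persulfate oxidation (a phenolate carbon attacks peroxydisulfate oxygen to give an aryl sulfate), the oxygenation of carbon nucleophiles by arenesulfonyl peroxides, and the oxenoid hydroxylation of organolithiums by LiOOtBu or Me3SiOOSiMe3; KHF2 then cleaves both aryl silyl ethers at a mild pH that the sulfate monoester tolerates, the resin exchanges Bu4N+ for H+, and no stereocentre is formed.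

**Compound list**
1 | diosmetin, 5,7-dihydroxy-2-(3-hydroxy-4-methoxyphenyl)-4H-chromen-4-one (achiral) | Oc1cc(O)c2c(=O)cc(-c3ccc(OC)c(O)c3)oc2c1 | starting material
2 | pilloin, 5-hydroxy-2-(3-hydroxy-4-methoxyphenyl)-7-methoxy-4H-chromen-4-one (achiral) | COc1cc(O)c2c(=O)cc(-c3ccc(OC)c(O)c3)oc2c1 | intermediate
3 | 5,3'-bis-O-TBS-pilloin (achiral) | COc1cc(O[Si](C)(C)C(C)(C)C)c2c(=O)cc(-c3ccc(OC)c(O[Si](C)(C)C(C)(C)C)c3)oc2c1 | intermediate
4 | 3-lithio-5,3'-bis-O-TBS-pilloin (not isolated) | COc1cc(O[Si](C)(C)C(C)(C)C)c2c(=O)c([Li])c(-c3ccc(OC)c(O[Si](C)(C)C(C)(C)C)c3)oc2c1 | intermediate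
5 | tetrabutylammonium 5,3'-bis-O-TBS-ombuin 3-sulfate (not isolated) | COc1cc(O[Si](C)(C)C(C)(C)C)c2c(=O)c(OS(=O)(=O)[O-])c(-c3ccc(OC)c(O[Si](C)(C)C(C)(C)C)c3)oc2c1.CCCC[N+](CCCC)(CCCC)CCCC | intermediate
6 | tetrabutylammonium ombuin 3-O-sulfate (not isolated) | COc1cc(O)c2c(=O)c(OS(=O)(=O)[O-])c(-c3ccc(OC)c(O)c3)oc2c1.CCCC[N+](CCCC)(CCCC)CCCC | intermediate
7 | ombuin 3-O-sulfate (achiral) | COc1cc(O)c2c(=O)c(OS(=O)(=O)O)c(-c3ccc(OC)c(O)c3)oc2c1 | target

**Total step count:** 3. **Longest linear sequence:** 3 steps (1 → 2 → 3 → 7).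

**Steps most likely to fail**

Most at risk is step 3, the new C3–O bond formation. Electron transfer with cage escape, or poor solubility of the persulfate at −78 °C, would simply return 3. The returned 3 is recovered as 2 after desilylation.

The fallback uses only known chemistry. It sets out from 3 and comes back at 5.
- 3 is lithiated to 4 as before and trapped by B(OMe)3 as lithium (5,3'-bis-O-TBS-pilloin-3-yl)trimethoxyborate F1.
- H2O2/AcOH oxidises this to 5,3'-bis-O-TBS-ombuin F2. This is the established lithiation–borylation–oxidation route to flavonols.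
- The only free OH of F2 is sulfated with Bu4NHSO4 and dicyclohexylcarbodiimide in pyridine to give 5.
- 5 is finished with KHF2 and the acid resin as in step 3.

In this fallback the C3–O and O–S bonds are made in separate, precedented operations.

Second is step 2. The chelated 5-OH may silylate incompletely, or the 5-O-silyl group may be lost on handling. The fallback changes the protecting-group class and the mode of release. It sets out from 2 and comes back at 6.
- BnBr, K2CO3, DMF, 80 °C gives 5,3'-di-O-benzylpilloin F3.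
- LiN(iPr)2 at −78 °C gives 3-lithio-5,3'-di-O-benzylpilloin F4.
- The persulfate quench gives tetrabutylammonium 5,3'-di-O-benzylombuin 3-sulfate F5.
- Neutral hydrogenolysis (H2, Pd/C, MeOH), which sulfate salts survive, gives 6.

Third is step 1. Some 3'-O-methylation or double methylation may accompany the 7-O-methylation. The fallback replaces acidity control with leaving-group control. It sets out from 1 and comes back at 2.
- Ac2O/pyridine gives diosmetin triacetate F6.
- MeI and K2CO3 in refluxing acetone exchange only the most labile 7-acetate for methyl. This is the known selective 7-alkylation of flavone peracetates, and it gives 5,3'-di-O-acetylpilloin F7.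
- Catalytic K2CO3 in MeOH removes the two remaining acetates to give 2.

**Further compounds**
F1 | step 3 | lithium (5,3'-bis-O-TBS-pilloin-3-yl)trimethoxyborate | COc1cc(O[Si](C)(C)C(C)(C)C)c2c(=O)c([B-](OC)(OC)OC)c(-c3ccc(OC)c(O[Si](C)(C)C(C)(C)C)c3)oc2c1.[Li+]
F2 | step 3 | 5,3'-bis-O-TBS-ombuin | COc1cc(O[Si](C)(C)C(C)(C)C)c2c(=O)c(O)c(-c3ccc(OC)c(O[Si](C)(C)C(C)(C)C)c3)oc2c1
F3 | step 2 | 5,3'-di-O-benzylpilloin | COc1cc(OCc5ccccc5)c2c(=O)cc(-c3ccc(OC)c(OCc4ccccc4)c3)oc2c1
F4 | step 2 | 3-lithio-5,3'-di-O-benzylpilloin | COc1cc(OCc5ccccc5)c2c(=O)c([Li])c(-c3ccc(OC)c(OCc4ccccc4)c3)oc2c1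
F5 | step 2 | tetrabutylammonium 5,3'-di-O-benzylombuin 3-sulfate | COc1cc(OCc5ccccc5)c2c(=O)c(OS(=O)(=O)[O-])c(-c3ccc(OC)c(OCc4ccccc4)c3)oc2c1.CCCC[N+](CCCC)(CCCC)CCCC
F6 | step 1 | diosmetin triacetate | CC(=O)Oc1cc(OC(C)=O)c2c(=O)cc(-c3ccc(OC)c(OC(C)=O)c3)oc2c1
F7 | step 1 | 5,3'-di-O-acetylpilloin | COc1cc(OC(C)=O)c2c(=O)cc(-c3ccc(OC)c(OC(C)=O)c3)oc2c1
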